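Target cannot be an end product: in birch its reading fell from 15.1 % at 40.0 min to 12.8 % at 90.0 min, while substrate went on falling from 68.8 % to 62.2 %. So I needed the height of the rise and the rate of the fall, and I joined them at the peak.

| setting | birch | maple | oak | east | south-east | west |
|---|---|---|---|---|---|---|
| substrate | 1 M | 1 M | 1.5 M | 1.0 M | 1.0 M | 1.0 M |
| partner | 0.55 M | 2.2 M | 1.1 M | 1.10 M | 1.10 M | 1.10 M |
| temperature | 85 °C | 110 °C | 85 °C | 90 °C | 110 °C | 130 °C |
| remark | run made earlier | run made earlier | run made earlier |  |  |  |
| time |  |  |  | 80 min | 80 min | 80 min |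

| run | time / min | target / % | substrate / % |
|---|---|---|---|
| birch | 8.00 | 6.4 | 87.0 |
| birch | 25.0 | 12.8 | 75.1 |
| birch | 40.0 | 15.1 | 68.8 |
| birch | 60.0 | 14.0 | 65.4 |
| birch | 90.0 | 12.8 | 62.2 |
| maple | 8.00 | 48.7 | 12.7 |
| maple | 15.0 | 45.4 | 8.9 |
| maple | 20.0 | 40.6 | 7.1 |
| maple | 30.0 | 33.7 | 5.8 |
| oak | 8.00 | 12.1 | 77.7 |
| oak | 15.0 | 17.3 | 68.5 |
| oak | 25.0 | 20.7 | 60.6 |
| oak | 50.0 | 21.0 | 54.2 |
| oak | 90.0 | 18.4 | 49.2 |

(standard deviation of a reading: 0.5 percentage points)

- the analysis behind the earlier runs scatters by 0.5 percentage points, standard deviation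
- a reading or a percentage of target counts all its forms, free or not
- a reading of substrate is of its free form alone

- which flask leads in amount of target, in percent of the substrate charged ("all alike" within 1.5 percentage points) (east / south-east / west / all alike)
- how much target is there at the end, in percent of the substrate charged: east
- how much target is there at the end, in percent of the substrate charged: south-east
- how much target is there at the end, in percent of the substrate charged: west

For the height I used birch and oak, where partner was the limiting reagent (0.55 M against 1 M, 1.1 M against 1.5 M). The top target reading of birch, taken as an amount per amount of partner charged, came to 27.5 %, and I took this reading as the peak yield on partner, the peak amount of target, all forms counted, per amount of partner charged. The top reading of oak, at the same temperature, came to 28.6 % on the same count. Maple, with partner in excess, gave 22.1 % at its first reading, so carrying the yield to east, with 1.10 M on 1.0 M, was a bet.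

For the fall I assumed first-order loss past the peak. Birch gave 0.00330 min⁻¹ and maple, from 15.0 min to 30.0 min, gave 0.0199 min⁻¹. Interpolating the logarithm linearly in temperature gave 0.00473 min⁻¹ for east and, extrapolated, 0.0834 min⁻¹ for west. I dated the peak in east by birch and the hotter peaks by maple's first reading:

east: 30.2 % × exp(−0.00473 min⁻¹ × (80 min − 40.0 min)) = 25.0 %

south-east: 30.2 % × exp(−0.0199 min⁻¹ × (80 min − 8.00 min)) = 7.22 %

west: 30.2 % × exp(−0.0834 min⁻¹ × (80 min − 8.00 min)) = 0.0743 %

So I put east ahead. The forecast also chose east, with 30 %, 9 % and 0.5 %, on the ground that “Target itself decays”; for east my figure was lower than the forecast's.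

The flasks gave 24.1 % in east, 4.18 % in south-east and 0.210 % in west, so east led.

    substrate + partner ⇌ target (K = 1.30 L mol⁻¹, k = 10.4 L mol⁻¹ h⁻¹, Ea = 96.0 kJ mol⁻¹, ΔH = 27.0 kJ mol⁻¹)
    substrate + partner ⇌ isomer of the product (K = 148 L mol⁻¹, k = 5.96 L mol⁻¹ h⁻¹, Ea = 80.0 kJ mol⁻¹, ΔH = −3.00 kJ mol⁻¹)
    target → over-reaction product (k = 1.59 h⁻¹, Ea = 118 kJ mol⁻¹)
    partner + target ⇌ idle adduct, settled at all times (K = 2.80 L mol⁻¹, ΔH = −41.0 kJ mol⁻¹)
    partner → decomposed reagent (k = 0.295 h⁻¹, Ea = 126 kJ mol⁻¹)
    (constants at 110 °C)

East held 28.4 % of target at 40.0 min, less than the 30.2 % that the peak yield on partner gave it, and 24.1 % at 80.0 min. A neighbour of east was charged with 0.44 M of partner, 0.440 equiv, short of partner as birch was. The same yield gave it 12.1 % at the peak and, after the same fall, 10.0 %. That neighbour held 8.67 % of target, with 68 % of its substrate still unbound.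

The numbers in the tables were generated by integration for substances that don't exist; the scatter is artificial.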